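Ring A is cut across C1–C2 and C4–C5 (labdane numbering). In the key step a three-carbon reagent that carries a phosphonium ylide at C2 and a phosphonoacetate carbanion at C4 condenses with a ring-B keto aldehyde: a Wittig reaction makes C1=C2 and an intramolecular Horner–Wadsworth–Emmons reaction makes C4=C5, closing ring A in one operation. The step exploits the 1,3-relationship of the formyl carbon C1 and the ketone carbon C5 on the quaternary C10. The precursor is a 2-formyl-2-methylcyclohexane-1,4-dione with the citronellol-derived side chain at C9, assembled by an enantioselective Diels–Alder reaction. Reductive methylation of the C4=C5 enoate then sets C5 and C4.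

Key step: step 9

Remark on numbering: labdane numbering (C1–C20) is used for all ring compounds from 6 on; α is the ring face opposite the C10 methyl.
Assumption: the (R)-oxazaborolidinium cation is taken to direct the diene to the enal face that gives the C10 configuration drawn in 6; if the sense is opposite, its enantiomer is used and nothing else changes.

Step 1
Reactants: 1 (S)-citronellol
Product: 2 (S)-citronellyl triisopropylsilyl ether
Conditions: TIPSCl, imidazole, DMF, rt
Reagents that add atoms: chlorotri(propan-2-yl)silane, CC(C)[Si](Cl)(C(C)C)C(C)C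
Why: Standard silylation of a primary alcohol; the TIPS ether should survive the Lewis-acidic, hydridic, basic and dissolving-metal steps until the fluoride deprotection, and C13 (S) comes from the chiral pool.

Step 2
Reactants: 2 (S)-citronellyl triisopropylsilyl ether
Product: 4 (2E,6S)-2,6-dimethyl-8-(triisopropylsilyloxy)oct-2-enal, via allylic alcohol 3 (not isolated)
Conditions: SeO2 (1.3 equiv), 1,4-dioxane, 80 °C
Reagents that add atoms: selenium dioxide, O=[Se]=O
Why: Riley allylic oxidation (ene reaction then [2,3]-shift) should attack the E-methyl of the trisubstituted alkene and carry the E-allylic alcohol on to the E-enal, which already holds C1, C9–C16 and C20 of the target.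

Step 3
Reactants: 4 (2E,6S)-2,6-dimethyl-8-(triisopropylsilyloxy)oct-2-enal; 5 (1E,3E)-buta-1,3-diene-1,4-diyl diacetate
Product: 6 ring-B diacetoxy aldehyde (C5-OAc, C8-OAc, C6=C7, C10 with β-methyl and α-formyl, C9 with β side chain)
Conditions: (R)-3,3-diphenyl-1-(o-tolyl)tetrahydro-1H,3H-pyrrolo[1,2-c][1,3,2]oxazaborole (20 mol %), HNTf2 (16 mol %), 5 (2.5 equiv), CH2Cl2, −40 °C to rt
Reagents that add atoms: none
Why: Lewis-acid-catalysed Diels–Alder reaction of an α-methyl enal with a 1-acyloxy diene, in which the chiral oxazaborolidinium cation fixes the face of attack at C10 (catalyst control, the remote C13 has no influence), suprafacial addition to the E-enal places the C9 side chain cis to the C10 methyl, the symmetric diene removes any regiochemical question, and the expected endo sense at C5 and C8 is irrelevant because both become carbonyl carbons.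

Step 4
Reactants: 6 ring-B diacetoxy aldehyde
Product: 7 ring-B enetriol
Conditions: LiAlH4, THF, 0 °C
Reagents that add atoms: none
Why: Hydride reduction of the aldehyde and reductive cleavage of both acetates in one operation avoids basic methanolysis of a β-acetoxy aldehyde, which could undergo retro-aldol cleavage.

Step 5
Reactants: 7 ring-B enetriol
Product: 8 ring-B triol
Conditions: H2 (1 atm), Rh/Al2O3, EtOAc, rt
Reagents that add atoms: none
Why: Heterogeneous hydrogenation of the cis-disubstituted C6=C7 alkene, with rhodium on alumina chosen because it causes little hydrogenolysis of allylic C–O bonds.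

Step 6
Reactants: 8 ring-B triol
Product: 9 ring-B keto aldehyde (C5=O, C8=O, formyl C1 on C10)
Conditions: (COCl)2, DMSO, CH2Cl2, −78 °C; i-Pr2NEt, −78 to −20 °C
Reagents that add atoms: none
Why: Swern oxidation of all three hydroxyl groups under cold, weakly basic conditions should give the non-enolisable β-keto aldehyde without deformylation and without epimerising C9.

Step 7
Reactants: 10 (diethoxyphosphoryl)acetic acid; 11 2-(trimethylsilyl)ethanol
Product: 12 2-(trimethylsilyl)ethyl (diethoxyphosphoryl)acetate
Conditions: DCC, DMAP (cat.), CH2Cl2, 0 °C to rt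
Reagents that add atoms: none
Why: Steglich esterification; the 2-(trimethylsilyl)ethyl ester is chosen because fluoride later frees the hindered C19 carboxyl together with the silyl ether.

Step 8
Reactants: 12 2-(trimethylsilyl)ethyl (diethoxyphosphoryl)acetate; 13 triphenyl(vinyl)phosphonium bromide
Product: 14 phosphonium–phosphonate salt (racemic)
Conditions: DBU (10 mol %), 12 (2 equiv), CH2Cl2, rt; precipitation with Et2O
Reagents that add atoms: none
Why: Base-catalysed Michael addition of the phosphonoacetate carbanion to the vinylphosphonium salt followed by proton transfer gives the C2–C3–C4(C19) unit; the new centre at C4 is racemic and becomes sp2 in step 9.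

Step 9
Reactants: 9 ring-B keto aldehyde; 14 phosphonium–phosphonate salt
Product: 17 2-(trimethylsilyl)ethyl 8-oxo-15-(triisopropylsilyloxy)-17,18-dinorlabda-1,4-dien-19-oate, via ylide phosphonate anion 15 (not isolated), via Wittig alkene anion 16 (not isolated)
Conditions: 14 (1.2 equiv), KN(SiMe3)2 (2.4 equiv), THF, −78 °C; then 9, −78 °C to rt, then 45 °C
Reagents that add atoms: none
Why: Double deprotonation of 14 gives 15, whose non-stabilised ylide carbon C2 olefinates the aldehyde C1 at −78 °C (Wittig reaction), after which the phosphonoacetate carbanion C4 of 16 adds to the C5 ketone and loses diethyl phosphate (intramolecular Horner–Wadsworth–Emmons reaction), so that C1=C2 and C4=C5 are formed in one flask. The closest known reaction type is the double carbonyl olefination of dicarbonyl compounds with bis-phosphorus reagents (bis-Wittig and Wittig–Horner ring closures). Ring A closes in the second olefination by 6-exo-trig attack of C4 on the C5 carbonyl followed by syn-elimination from the oxaphosphetane. No new stereocentre is created: C10 is untouched, both new alkenes are held cis in the ring, and only the Z-alkene expected from the salt-free potassium ylide can cyclise. The step needs the pairing ylide/aldehyde and phosphonate/C5 ketone rather than the reverse or attack on the C8 ketone; this should be secured by the far higher reactivity of the ylide toward the aldehyde (irreversible oxaphosphetane formation against reversible phosphonate addition) and by ring size (six-membered closure at C5 against seven-membered at C8). C9 should not epimerise because the ylide is consumed by the aldehyde and the phosphonate carbanion is too weak a base to enolise the C8 ketone.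

Step 10
Reactants: 17 dienyl keto ester
Product: 18 2-(trimethylsilyl)ethyl 8-oxo-15-(triisopropylsilyloxy)-17,18-dinorlabd-4-en-19-oate
Conditions: H2 (1 atm), Pd/C, EtOAc, rt
Reagents that add atoms: none
Why: Chemoselective hydrogenation of the disubstituted C1=C2 alkene; the tetrasubstituted, ester-conjugated C4=C5 alkene and the ketone are expected to be inert under these conditions.

Step 11
Reactants: 18 keto enoate
Product: 19 2-(trimethylsilyl)ethyl 15-(triisopropylsilyloxy)-18-norlabda-4,8(17)-dien-19-oate
Conditions: Zn, CH2Br2, TiCl4, THF/CH2Cl2, 0 °C to rt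
Reagents that add atoms: dibromomethane, BrCBr
Why: Takai–Lombardo methylenation converts the hindered, enolisable C8 ketone into the exocyclic C8=C17 alkene under non-basic conditions, so that C9 keeps the configuration set in step 3 and the conjugated ester is left alone.

Step 12
Reactants: 19 dienyl ester
Product: 21 2-(trimethylsilyl)ethyl (4S,5R,9S,10R,13S)-15-(triisopropylsilyloxy)labd-8(17)-en-19-oate, via lithium ester enolate 20 (not isolated)
Conditions: Li (2.2 equiv), NH3(l)/THF, t-BuOH (1 equiv), −78 °C; then MeI, −78 to −33 °C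
Reagents that add atoms: iodomethane, CI
Why: Birch-type reductive alkylation of the α,β-unsaturated ester: two-electron reduction and protonation of C5 anti to the C10 methyl should give the trans-fused enolate (5R), and methyl iodide then approaches C4 from the equatorial α face away from the axial C10 methyl, placing CH3 α and the ester β (4S), while the isolated exocyclic alkene is not reduced by lithium in ammonia.

Step 13
Reactants: 21 fully protected labdenoate
Product: 22 (4S,5R,9S,10R,13S)-15-hydroxylabd-8(17)-en-19-oic acid (imbricatolic acid)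
Conditions: TBAF, THF, rt to 50 °C; aq. NH4Cl
Reagents that add atoms: none
Why: Fluoride cleaves the TIPS ether and fragments the 2-(trimethylsilyl)ethyl ester with loss of ethene, a deprotection that does not need access to the hindered axial carboxyl and leaves the exocyclic alkene alone.

Step 14
Reactants: 22 imbricatolic acid; 23 stearoyl chloride
Product: 24 (4S,5R,9S,10R,13S)-15-(octadecanoyloxy)labd-8(17)-en-19-oic acid (target)
Conditions: 23 (1.1 equiv), pyridine, DMAP (cat.), CH2Cl2, 0 °C to rt; aq. work-up
Reagents that add atoms: none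
Why: O-Acylation of the primary C15 alcohol; the hindered tertiary C19 acid should not compete, and any mixed anhydride formed from it is hydrolysed back to the free acid on aqueous work-up.

Compound list
1 | (S)-citronellol, (3S)-3,7-dimethyloct-6-en-1-ol | CC(C)=CCC[C@H](C)CCO | starting material
2 | (S)-citronellyl triisopropylsilyl ether | CC(C)=CCC[C@H](C)CCO[Si](C(C)C)(C(C)C)C(C)C | intermediate
3 | (2E,6S)-2,6-dimethyl-8-(triisopropylsilyloxy)oct-2-en-1-ol | C/C(CO)=C\CC[C@H](C)CCO[Si](C(C)C)(C(C)C)C(C)C | intermediate (not isolated)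
4 | (2E,6S)-2,6-dimethyl-8-(triisopropylsilyloxy)oct-2-enal | C/C(C=O)=C\CC[C@H](C)CCO[Si](C(C)C)(C(C)C)C(C)C | intermediate
5 | (1E,3E)-buta-1,3-diene-1,4-diyl diacetate | CC(=O)O/C=C/C=C/OC(C)=O | starting material
6 | 2,5-diacetoxy-1-methyl-6-[(3S)-3-methyl-5-(triisopropylsilyloxy)pentyl]cyclohex-3-ene-1-carbaldehyde (formyl cis to both acetoxy groups and trans to the side chain; ring C1 = labdane C10) | CC(=O)O[C@@H]1C=C[C@H](OC(C)=O)[C@](C)(C=O)[C@H]1CC[C@H](C)CCO[Si](C(C)C)(C(C)C)C(C)C | intermediate
7 | 5-(hydroxymethyl)-5-methyl-6-[(3S)-3-methyl-5-(triisopropylsilyloxy)pentyl]cyclohex-2-ene-1,4-diol (configuration as in 6) | O[C@@H]1C=C[C@H](O)[C@](C)(CO)[C@H]1CC[C@H](C)CCO[Si](C(C)C)(C(C)C)C(C)C | intermediate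
8 | 2-(hydroxymethyl)-2-methyl-3-[(3S)-3-methyl-5-(triisopropylsilyloxy)pentyl]cyclohexane-1,4-diol (configuration as in 6) | O[C@@H]1CC[C@H](O)[C@](C)(CO)[C@H]1CC[C@H](C)CCO[Si](C(C)C)(C(C)C)C(C)C | intermediate
9 | (1S,6R)-1-methyl-6-[(3S)-3-methyl-5-(triisopropylsilyloxy)pentyl]-2,5-dioxocyclohexane-1-carbaldehyde (labdane C5=O, C8=O, formyl C1 on C10, formyl trans to the side chain) | O=C1CCC(=O)[C@](C)(C=O)[C@H]1CC[C@H](C)CCO[Si](C(C)C)(C(C)C)C(C)C | intermediate
10 | (diethoxyphosphoryl)acetic acid | CCOP(=O)(CC(=O)O)OCC | starting material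
11 | 2-(trimethylsilyl)ethanol | C[Si](C)(C)CCO | starting material
12 | 2-(trimethylsilyl)ethyl (diethoxyphosphoryl)acetate | CCOP(=O)(CC(=O)OCC[Si](C)(C)C)OCC | intermediate
13 | triphenyl(vinyl)phosphonium bromide | C=C[P+](c1ccccc1)(c1ccccc1)c1ccccc1.[Br-] | starting material
14 | [3-(diethoxyphosphoryl)-4-oxo-4-[2-(trimethylsilyl)ethoxy]butyl]triphenylphosphonium bromide (racemic) | CCOP(=O)(OCC)C(CC[P+](c1ccccc1)(c1ccccc1)c1ccccc1)C(=O)OCC[Si](C)(C)C.[Br-] | intermediate
15 | potassium salt of the ylide–phosphonate carbanion of 14 (ylide at C2, carbanion at C4) | CCOP(=O)(OCC)[C-](CC=P(c1ccccc1)(c1ccccc1)c1ccccc1)C(=O)OCC[Si](C)(C)C.[K+] | intermediate (not isolated)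
16 | potassium salt of the (Z)-C1=C2 alkenyl phosphonoacetate carbanion (Wittig product of 9 and 15) | O=C1CCC(=O)[C@](C)(/C=C\C[C-](P(=O)(OCC)OCC)C(=O)OCC[Si](C)(C)C)[C@H]1CC[C@H](C)CCO[Si](C(C)C)(C(C)C)C(C)C.[K+] | intermediate (not isolated)
17 | 2-(trimethylsilyl)ethyl 8-oxo-15-(triisopropylsilyloxy)-17,18-dinorlabda-1,4-dien-19-oate (9α-H, 10β-CH3, 13S) | O=C1CCC2=C(C(=O)OCC[Si](C)(C)C)CC=C[C@]2(C)[C@H]1CC[C@H](C)CCO[Si](C(C)C)(C(C)C)C(C)C | intermediate
18 | 2-(trimethylsilyl)ethyl 8-oxo-15-(triisopropylsilyloxy)-17,18-dinorlabd-4-en-19-oate (9α-H, 10β-CH3, 13S) | O=C1CCC2=C(C(=O)OCC[Si](C)(C)C)CCC[C@]2(C)[C@H]1CC[C@H](C)CCO[Si](C(C)C)(C(C)C)C(C)C | intermediate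
19 | 2-(trimethylsilyl)ethyl 15-(triisopropylsilyloxy)-18-norlabda-4,8(17)-dien-19-oate (9α-H, 10β-CH3, 13S) | C=C1CCC2=C(C(=O)OCC[Si](C)(C)C)CCC[C@]2(C)[C@H]1CC[C@H](C)CCO[Si](C(C)C)(C(C)C)C(C)C | intermediate
20 | lithium enolate of 2-(trimethylsilyl)ethyl 15-(triisopropylsilyloxy)-18-norlabd-8(17)-en-19-oate (5α-H) | C=C1CC[C@@H]2[C@](C)(CCCC2=C([O-])OCC[Si](C)(C)C)[C@H]1CC[C@H](C)CCO[Si](C(C)C)(C(C)C)C(C)C.[Li+] | intermediate (not isolated)
21 | 2-(trimethylsilyl)ethyl (4S,5R,9S,10R,13S)-15-(triisopropylsilyloxy)labd-8(17)-en-19-oate | C=C1CC[C@@H]2[C@](C)(CCC[C@]2(C)C(=O)OCC[Si](C)(C)C)[C@H]1CC[C@H](C)CCO[Si](C(C)C)(C(C)C)C(C)C | intermediate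
22 | (4S,5R,9S,10R,13S)-15-hydroxylabd-8(17)-en-19-oic acid (imbricatolic acid) | C=C1CC[C@@H]2[C@](C)(CCC[C@]2(C)C(=O)O)[C@H]1CC[C@H](C)CCO | intermediate
23 | stearoyl chloride (octadecanoyl chloride) | CCCCCCCCCCCCCCCCCC(=O)Cl | starting material
24 | (4S,5R,9S,10R,13S)-15-(octadecanoyloxy)labd-8(17)-en-19-oic acid (CNP0298278.1) | C=C1CC[C@@H]2[C@](C)(CCC[C@]2(C)C(=O)O)[C@H]1CC[C@H](C)CCOC(=O)CCCCCCCCCCCCCCCCC | target

Total step count: 14. Longest linear sequence: 12 steps (steps 1–6 and 9–14); steps 7 and 8 prepare the C2–C4 reagent.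

Steps most likely to fail

Step 9. What may go wrong: mis-pairing of the two phosphorus nucleophiles with the two carbonyl groups, formation of the E-alkene that cannot cyclise, or deformylation of the β-keto aldehyde after reversible addition of the phosphonate carbanion. The fallback sets out from 9 and returns at 17, still closing ring A in one flask but with a single phosphorus centre. The salt-free ylide from [3-(1,3-dioxolan-2-yl)propyl]triphenylphosphonium bromide (KN(SiMe3)2, THF, −78 °C) olefinates the aldehyde to give the (Z)-alkenyl keto acetal F1. Aqueous HCl added to the same flask unmasks the C19 aldehyde, and pyrrolidinium acetate then drives the intramolecular aldol condensation of C4 onto the C5 ketone to give the dienal F2. Pinnick oxidation (NaClO2, NaH2PO4, 2-methylbut-2-ene) gives the dienoic acid F3, and Steglich esterification with 11 returns 17.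

Step 3. What may go wrong: sluggish cycloaddition of the only moderately electron-rich diacetoxy diene with the trisubstituted enal, with diene decomposition and loss of facial control at the temperature then needed. The fallback sets out from 4 and returns at 9. 2,5-Bis(trimethylsilyloxy)furan, a far more nucleophilic four-carbon partner, is used under the same oxazaborolidinium catalysis at −78 °C to give the oxa-bridged cycloadduct F4. This is hydrolysed on acidic work-up to the ene-1,4-dione aldehyde F5, whose C6=C7 bond is reduced with Zn dust in AcOH to give 9 directly; steps 4–6 are then not needed.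

Step 12. What may go wrong: protonation of the ester enolate before it is methylated, or over-reduction of the ester, so that the quaternary C4 is not formed cleanly.

Further compounds
F1 | step 9 | 1-[(1Z)-4-(1,3-dioxolan-2-yl)but-1-en-1-yl]-1-methyl-6-[(3S)-3-methyl-5-(triisopropylsilyloxy)pentyl]cyclohexane-2,5-dione (ring configuration as in 9) | O=C1CCC(=O)[C@](C)(/C=C\CCC2OCCO2)[C@H]1CC[C@H](C)CCO[Si](C(C)C)(C(C)C)C(C)C
F2 | step 9 | 8-oxo-15-(triisopropylsilyloxy)-17,18-dinorlabda-1,4-dien-19-al | O=C1CCC2=C(C=O)CC=C[C@]2(C)[C@H]1CC[C@H](C)CCO[Si](C(C)C)(C(C)C)C(C)C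
F3 | step 9 | 8-oxo-15-(triisopropylsilyloxy)-17,18-dinorlabda-1,4-dien-19-oic acid | O=C1CCC2=C(C(=O)O)CC=C[C@]2(C)[C@H]1CC[C@H](C)CCO[Si](C(C)C)(C(C)C)C(C)C
F4 | step 3 | 2-methyl-3-[(3S)-3-methyl-5-(triisopropylsilyloxy)pentyl]-1,4-bis(trimethylsilyloxy)-7-oxabicyclo[2.2.1]hept-5-ene-2-carbaldehyde (endo formyl) | C[Si](C)(C)O[C@@]12C=C[C@@](O[Si](C)(C)C)(O1)[C@](C)(C=O)[C@H]2CC[C@H](C)CCO[Si](C(C)C)(C(C)C)C(C)C
F5 | step 3 | 1-methyl-6-[(3S)-3-methyl-5-(triisopropylsilyloxy)pentyl]-2,5-dioxocyclohex-3-ene-1-carbaldehyde (ring configuration as in 9) | O=C1C=CC(=O)[C@](C)(C=O)[C@H]1CC[C@H](C)CCO[Si](C(C)C)(C(C)C)C(C)C
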